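Counted in percent of its X, the summer run stalls lower than the noon run, 32.1% against 36.1%, yet in concentration it holds more L, 0.0481 M against 0.0361 M. Two chemists read these stalls differently.

| setting | noon | summer | flask |
|---|---|---|---|
| X | 0.10 M | 0.15 M | 0.10 M |
| E | 0.15 M | 0.15 M | 0.150 M |
| temperature | −20 °C | −20 °C | −20 °C |
| remark | the very flask that is asked about, followed so far | run made earlier |  |
| time |  |  | 30 min |

| run | time / min | L / % |
|---|---|---|
| noon | 1.50 | 1.0 |
| noon | 5.00 | 13.9 |
| noon | 8.00 | 21.4 |
| noon | 12.0 | 30.9 |
| noon | 20.0 | 36.1 |
| summer | 2.50 | 4.1 |
| summer | 8.00 | 20.1 |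
| summer | 15.0 | 30.0 |
| summer | 20.0 | 31.7 |
| summer | 30.0 | 32.1 |

(standard deviation of a reading: 1 percentage point)

- amber: at 30 min take out 90% of the L then present, then wait 15 min
- red: change nothing and wait 15 min more
- blue: at 30 min raise the temperature by 15 K, then wait 15 min
- teal: at 30 min add E, 50.0% of the amount charged, then wait 15 min

- L that was removed still counts
- the earlier runs do not show what temperature does; that part of a forecast is a guess
- additions bring no volume worth counting

- L, in percent of the X first charged, at 30 min
- which option adds most L ("none" when 2 percentage points or less is all one gets) (amber / red / blue / teal / none)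
- L present, with what was taken out counted in, in percent of the X first charged, after amber
- L present, with what was taken out counted in, in percent of the X first charged, after blue

The first sees a balance, X + E ⇌ L, that stops when forward and back are equal. The second sees E dying by itself, with L climbing as a first-order approach for as long as E lasts. In the summer run, the gap to the last reading falls from 28 percentage points at 2.50 min to 2.1 points at 15.0 min. That gives a reading of the dying rate, the rate at which the gap to the stall closes, of 0.207 /min. It is rough, since the later gap is not far above the scatter, and a balance could show a similar rate, so the climb does not part them.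

What parts them is the E left in the noon flask. On the second view, the share of its own charge left at time t is exp(−rate × t) whatever the charge, which makes 0.200% at 30 min. On the first view, with the forecast's L, about 75.5% remains. The second chemist therefore expects amber to bring nothing new and picks teal.

The forecast is the first chemist's: now 36.8% (35.3% to 39%), best amber, g1 51% (45% to 56%), g3 35% (28% to 42%). In its words, “Removing L re-drives the reaction”.

The simulation gives now 37.4%, g1 53.6%, g3 60.2%, and the best option is blue, adding 23 points; amber adds 16 points, teal 6.8 points, red 0.74 points. Neither pick stands. The value 53.6% lies inside the forecast's range for g1, but the steps below hold no X + E ⇌ L, and the balance among them that touches L is L ⇌ Q.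

    X ⇌ Z (K = 1.20, k = 0.00300 /s, Ea = 68.0 kJ/mol, ΔH = −75.0 kJ/mol)
    E → D (k = 0.00290 /s, Ea = 65.0 kJ/mol)
    E + L → G (k = 0.00320 /M/s, Ea = 41.0 kJ/mol)
    D → J (k = 0.00130 /s, Ea = 70.0 kJ/mol)
    Z + D → L (k = 0.0560 /M/s, Ea = 56.0 kJ/mol)
    L ⇌ Q (K = 0.860, k = 0.00270 /s, Ea = 69.0 kJ/mol, ΔH = −66.0 kJ/mol)
    (constants at −20 °C)

In the noon flask E, the limiting reagent, stands at 0.462% of its charge at 30.0 min, against the 0.200% from the dying rate, so the stall goes to the second chemist. A neighbour flask charged with 0.090 M of E holds 0.484% of its own charge at that time, the near-equal share that the dying rate expects. At 3.88 min in the noon flask, the forward step L into Q uses L 11 times as fast as E + L into G. At 30.0 min the noon flask holds Q at 30.9% of the X charged, beside L at 37.4%.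

Readings and results stem from a simulated flask from invented constants; the scatter is artificial.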